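## Structural features

The target 16 is a 1-aryl-1,2-dihydronaphthalene lignan. Its benzo ring A (C4a, C5 to C8, C8a) carries three neighbouring methoxy groups on C6, C7 and C8 and is fused to ring B (C1 to C4), whose only double bond, C3=C4, is conjugated with ring A. C1 carries a 3,4-dimethoxyphenyl group and lies peri to the C8 methoxy group; C2 and C3 each carry a hydroxymethyl group. The two stereocentres, C1 (R) and C2 (S), are adjacent and trans, and C3 is trigonal, so the stereochemical problem is a single vicinal pair. The molecule is fragile in several ways: it is one oxidation away from a 1-arylnaphthalene, C1 is doubly benzylic and ionisable next to two electron-rich rings, the C3 alcohol is allylic, and the styrene chromophore is photoactive. The real difficulty is absolute control of the trans C1/C2 pair with C3=C4 left in place and with no ring heteroatom to steer it. The key step uses the fact that C2–C3 joins the two ends of a hexatriene C2=C1–C8a=C4a–C4=C3, which borrows the C4a=C8a bond of ring A. After such a closure the hydrogen that C1 needs sits on C3, and the two CH2O arms on C2 and C3 can hold a C2-symmetric diacyl bridge.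

## Logic of the disconnections

16 to 15: no skeletal bond is cut; the two O–H groups of 16 become two acyl–oxygen bonds to one bridging diacyl unit. The reason is that the only functional handles near C2 and C3 are these two oxygens, and a chiral C2-symmetric bridge between them makes the closure of ring B intramolecular in its stereocontrol. The skeleton is unchanged. The forward step must cleave two ester links without touching C1, C2 or the C3=C4 bond.

15 to 13 (through 14): the C2–C3 bond is cut and the C1 hydrogen is returned to C3. This removes ring B and both stereocentres at once; what remains in 13 is a flat ortho-divinylarene whose stereochemical content is two alkene geometries and the tether. The forward step must be a light-driven conrotatory closure with both CH2O groups outside, a hydrogen shift that ends on C1 and not on C4, and one preferred helical sense of the triene.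

13 to 10 plus 12: both acyl–oxygen bonds of the 14-membered ring are cut. The macrocycle falls apart into an achiral diol and a chiral bis-electrophile. Because the diacyl unit is C2-symmetric, either hydroxyl may react first. The forward step needs high dilution and must not epimerise the tether.

12 to 11: the two C–Cl bonds are cut; this is plain activation of a purchasable enantiopure diacid and must only preserve its trans configuration.

10 to 8 plus 9: the C1–aryl bond (sp2–sp2) is cut. The geometry of the trisubstituted C1=C2 bond is thereby reduced to that of a vinyl iodide. The forward coupling must proceed with retention at a crowded carbon and tolerate two free hydroxyl groups.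

8 to 6 (through 7): the C1–I bond is cut and the C2 hydrogen removed, which leads back to an alkyne. The alkene geometry then comes from a stereospecific anti addition directed by the propargylic oxygen. The forward step must place the metal on C1, cis to CH2O, and must leave the cinnamyl alcohol alone.

6 to 4 plus 5: the C8a–C1 bond (sp2–sp) is cut, giving an aryl iodide and a three-carbon alkyne that already holds C1, C2 and the C2 oxygen. The forward coupling has to work at a position flanked by two ortho substituents.

4 to 3 to 2: the ester is traced back from the alcohol, and the C3=C4 bond is cut by olefination logic. C3 and its oxygenated carbon arrive as a two-carbon phosphonate, and the E geometry (CH2O outside) is the thermodynamic outcome.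

2 to 1: the C8a–I bond is cut. Both free positions of 1 are equivalent, so the halogen can only enter where C8a is needed.

## Other disconnections considered

Alternative 1: The cut goes through ring A (C8a–C4a and C5–C6). Ring A is traced back to a 3,4-dimethoxyfuran-2-yl group on C1 and a terminal alkyne on C4 in the furan–enyne A1, which already holds C1, C2, both silyloxymethyl groups and the C3=C4 bond.
- Forward step: heating A1 would bring about an intramolecular furan–alkyne Diels–Alder reaction that closes ring B. The oxygen bridge would open at C8a and ring A would aromatise as the C6 phenol A2. O-Methylation and desilylation would follow.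
- In its favour: the step is thermal, forms two carbon–carbon bonds and two rings, and has C3=C4 fixed in position from the start. There is no hydrogen-shift ambiguity and no photolabile product under the lamp. On these mechanistic points it is the better plan.
- Against it: the key step creates no stereocentre. C1 and C2 must be set in an open chain beforehand, where C1 is an epimerisable furyl(aryl)methine. Electron-rich dialkoxyfurans are sensitive to acid and air, and an unactivated terminal alkyne needs forcing temperatures. Two steps and a pair of protecting groups follow the key step.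
- Comparison: equal in final oxidation level of the CH2O groups; safer in mechanism; poorer in stereochemical economy; judged longer in step count because A1 needs its own stereocontrolled synthesis.

Alternative 2: The cut is C1–C2 and C3–C4, so ring B comes from the ortho-benzylbenzaldehyde A3 and dimethyl fumarate A4.
- Forward step: irradiation of A3 at 365 nm would give an (E,E)-hydroxy-ortho-quinodimethane by photoenolisation. Cycloaddition to A4 on a Ti(OiPr)4/TADDOL template would give the hydroxytetralin diester A5. Dehydration across C3–C4 and reduction of both esters would follow.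
- In its favour: it is convergent, A3 should be one or two steps from 2, and two bonds and four stereocentres are formed at once. Templated asymmetric photoenolisation/Diels–Alder reactions have precedent with related aldehydes. It is therefore closer to known chemistry and probably the shortest of the four plans; on both counts it is better than the chosen one.
- Against it: a fumarate diester binds the titanium template less well than the enones used in the precedent. The hydrogen to be abstracted sits on a diarylmethylene next to the C8 methoxy group. The chiral titanium reagent is stoichiometric. Two of the four new stereocentres (C3, C4) are destroyed again, the esters are at the wrong oxidation level, and the dehydration must not epimerise C2 or aromatise ring B.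
- Comparison: the chosen plan gives C3=C4 and both CH2O groups at their final oxidation level in one isomerisation of full atom economy, with one step after the key step against two here. Both plans use light and share the risk of secondary photochemistry.

Alternative 3: The cut is the bond from C2 to its oxygenated carbon together with C1–C8a, leading to the dienyl orthoformate A6.
- Forward step: a confined chiral imidodiphosphorimidate Brønsted acid would ionise A6 to a dialkoxycarbenium ion. This would attack C2 of the diene and close a five-membered cyclic acetal. The resulting C1 cation would be trapped by ring A to close ring B and give the methoxytetrahydrofuran A7. Acetal hydrolysis and reduction would follow.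
- In its favour: stereocontrol is catalytic, with no stoichiometric chiral tether, and in this it is better than the chosen plan. It is thermal, forms two bonds, two rings and both stereocentres in one step, and starts from an achiral precursor of modest length.
- Against it: a Prins attack of a dialkoxycarbenium ion on a 1,3-diene followed by Friedel–Crafts closure is itself unprecedented, so it is no safer than the chosen key step. A strong acid with two very electron-rich arenes and a diene invites oligomerisation. C1 depends on the diastereoselectivity of the arene attack, and the C2 carbon arrives at the aldehyde oxidation level.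
- Comparison: equal in the number of bonds and stereocentres made and in overall length; better in using a catalyst; worse in needing two steps after the key step and in exposing 16-type intermediates to acid at the ionisable C1.

Key step: step 9

The tether is used as the enantiomer whose preferred helical sense of closure leads to (1R,2S); which one this is cannot be derived on paper. Because the tether stays in 15, the two possible outcomes are diastereomers and can be separated.

Step 1
Reactants: 1 3,4,5-trimethoxybenzaldehyde
Product: 2 2-iodo-3,4,5-trimethoxybenzaldehyde
Conditions: I2, CF3CO2Ag, CH2Cl2, 0 °C to rt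
Reagents that add atoms: iodine, II
Why: Silver-assisted electrophilic aromatic iodination; the two free ring positions are equivalent and each is ortho and para to a methoxy group, so one mono-iodide should form, and the iodide (not the bromide) is chosen to ease the later coupling at this crowded position.

Step 2
Reactants: 2 2-iodo-3,4,5-trimethoxybenzaldehyde
Product: 3 ethyl (2E)-3-(2-iodo-3,4,5-trimethoxyphenyl)prop-2-enoate
Conditions: (EtO)2P(O)CH2CO2Et, NaH, THF, 0 °C to rt
Reagents that add atoms: triethyl phosphonoacetate, CCOC(=O)CP(=O)(OCC)OCC
Why: Horner–Wadsworth–Emmons olefination; the stabilised phosphonate anion should give the E-enoate, which places the future C3 substituent outside on the triene terminus.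

Step 3
Reactants: 3 ethyl (2E)-3-(2-iodo-3,4,5-trimethoxyphenyl)prop-2-enoate
Product: 4 (2E)-3-(2-iodo-3,4,5-trimethoxyphenyl)prop-2-en-1-ol
Conditions: iBu2AlH, CH2Cl2, −78 °C to 0 °C
Reagents that add atoms: none
Why: 1,2-Reduction of the enoate by iBu2AlH at low temperature should give the allylic alcohol without touching the aryl iodide or the alkene geometry.

Step 4
Reactants: 4 (2E)-3-(2-iodo-3,4,5-trimethoxyphenyl)prop-2-en-1-ol; 5 propargyl alcohol
Product: 6 (2E)-3-[2-(3-hydroxyprop-1-yn-1-yl)-3,4,5-trimethoxyphenyl]prop-2-en-1-ol
Conditions: Pd(PPh3)2Cl2 (cat.), CuI (cat.), Et3N, THF, degassed, 50 °C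
Reagents that add atoms: none
Why: Sonogashira coupling; aryl iodides couple under mild conditions, so the two free hydroxyl groups need no protection, and no ring closure onto the neighbouring alkene is geometrically available to the arylpalladium intermediate.

Step 5
Reactants: 6 (2E)-3-[2-(3-hydroxyprop-1-yn-1-yl)-3,4,5-trimethoxyphenyl]prop-2-en-1-ol
Product: 8 (2E)-3-{2-[(1Z)-3-hydroxy-1-iodoprop-1-en-1-yl]-3,4,5-trimethoxyphenyl}prop-2-en-1-ol, via vinylalanate 7 (not isolated)
Conditions: NaAlH2(OCH2CH2OMe)2 (excess), THF, 0 °C; EtOAc quench; then I2, THF, −78 °C to 0 °C
Reagents that add atoms: iodine, II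
Why: Alkoxide-directed trans-hydroalumination of the propargylic alcohol delivers hydride to C2 and aluminium to C1 within the five-membered alanate 7, and iodinolysis with retention should give the (Z)-iodide with iodine cis to CH2OH; the cinnamyl alkoxide is hydroaluminated only on heating and should survive at 0 °C.

Step 6
Reactants: 8 (2E)-3-{2-[(1Z)-3-hydroxy-1-iodoprop-1-en-1-yl]-3,4,5-trimethoxyphenyl}prop-2-en-1-ol; 9 3,4-dimethoxyphenylboronic acid
Product: 10 (2E)-3-{2-[(1E)-1-(3,4-dimethoxyphenyl)-3-hydroxyprop-1-en-1-yl]-3,4,5-trimethoxyphenyl}prop-2-en-1-ol
Conditions: Pd(dppf)Cl2 (cat.), K2CO3, 1,4-dioxane/H2O, 80 °C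
Reagents that add atoms: none
Why: Suzuki–Miyaura coupling with retention of alkene geometry puts the dimethoxyphenyl group where iodine was, cis to CH2OH, so the C2 CH2O group ends up trans to ring A (outside); both palladium couplings are run before any allylic ester exists, because allylic esters would ionise on zerovalent palladium.

Step 7
Reactants: 11 trans-cyclohexane-1,2-dicarboxylic acid of the handedness that delivers (1R,2S)-16
Product: 12 trans-cyclohexane-1,2-dicarbonyl dichloride
Conditions: (COCl)2, DMF (cat.), CH2Cl2, 0 °C to rt
Reagents that add atoms: oxalyl chloride, ClC(=O)C(=O)Cl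
Why: Acid chloride formation through the chloroiminium activator; no base is present, so the trans configuration next to the carbonyl groups should be kept.

Step 8
Reactants: 10 (2E)-3-{2-[(1E)-1-(3,4-dimethoxyphenyl)-3-hydroxyprop-1-en-1-yl]-3,4,5-trimethoxyphenyl}prop-2-en-1-ol; 12 trans-cyclohexane-1,2-dicarbonyl dichloride
Product: 13 14-membered cyclic trans-cyclohexane-1,2-dicarboxylate of diol 10 (both alkene geometries as in 10)
Conditions: pyridine, DMAP (cat.), CH2Cl2, slow simultaneous addition of 10 and 12, final concentration 1–2 mM, rt
Reagents that add atoms: none
Why: Double acylation to a macrodiolide under high dilution with nucleophilic catalysis; 12 is C2-symmetric, so either hydroxyl may react first and both mono-esters close to the same ring, and pyridine is preferred to a trialkylamine to avoid ketene formation and epimerisation of the tether.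

Step 9
Reactants: 13 14-membered cyclic trans-cyclohexane-1,2-dicarboxylate of diol 10
Product: 15 cyclic trans-cyclohexane-1,2-dicarboxylate (10-membered diester ring) of [(1R,2S)-1-(3,4-dimethoxyphenyl)-6,7,8-trimethoxy-1,2-dihydronaphthalene-2,3-diyl]dimethanol, via ortho-quinodimethane 14 (not isolated)
Conditions: hν (Pyrex-filtered Hg lamp, λ > 300 nm), degassed MeCN, 1 mM, 0 °C, flow reactor, partial conversion with recycling of 13
Reagents that add atoms: none
Why: Proposed new method: excitation of the twisted ortho-divinylarene chromophore of 13 should trigger conrotatory 6π electrocyclisation of the hexatriene C2=C1–C8a=C4a–C4=C3, which closes the six-membered ring B through the C2–C3 bond and contracts the 14-membered diolide to a 10-membered one in the ortho-quinodimethane 14; a thermal suprafacial 1,5-hydrogen shift from C3 to C1 should then restore ring A and leave C3=C4. The closest known reaction type is the photocyclisation of ortho-divinylbenzenes and 2-vinylbiaryls to dihydroarenes by 6π closure and 1,5-hydrogen shift; control of absolute configuration by a chiral diacyl tether is the new element. C2 is set in the electrocyclisation: its relation to C3 (trans) follows from conrotation with both CH2O groups outside, and its absolute configuration from the helical sense of the triene, whose two senses the C2-symmetric tether makes diastereomeric. C1 is set by the sigmatropic shift: the hydrogen leaves C3 and reaches C1 on the same face, anti to the C2 hydrogen, so the aryl group and the C2 substituent should end up trans. The six-atom tether can span the two CH2O carbons only when both vinyl arms are turned towards each other, so the ground state is confined to the s-cis/s-cis rotamers that the closure needs. The step also needs the hydrogen to go to C1 and not from C2 to C4; the peri clash between the C1 aryl group and the C8 methoxy group in 14 is relieved only when C1 becomes tetrahedral, which should favour the wanted terminus. The long-wavelength cut-off, low conversion per pass and exclusion of oxygen are meant to suppress secondary ring opening and aromatisation of 15.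

Step 10
Reactants: 15 cyclic trans-cyclohexane-1,2-dicarboxylate of [(1R,2S)-1-(3,4-dimethoxyphenyl)-6,7,8-trimethoxy-1,2-dihydronaphthalene-2,3-diyl]dimethanol
Product: 16 [(1R,2S)-1-(3,4-dimethoxyphenyl)-3-(hydroxymethyl)-6,7,8-trimethoxy-1,2-dihydronaphthalen-2-yl]methanol
Conditions: K2CO3 (cat.), MeOH, argon, rt
Reagents that add atoms: none
Why: Base-catalysed transesterification should cleave both ester links of the strained 10-membered diolide; neither C1 nor C2 is acidic under these conditions, and oxygen is excluded to avoid aromatisation.

Compound list

1 | 3,4,5-trimethoxybenzaldehyde | COc1cc(C=O)cc(OC)c1OC | starting material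
2 | 2-iodo-3,4,5-trimethoxybenzaldehyde | COc1cc(C=O)c(I)c(OC)c1OC | intermediate
3 | ethyl (2E)-3-(2-iodo-3,4,5-trimethoxyphenyl)prop-2-enoate | CCOC(=O)/C=C/c1cc(OC)c(OC)c(OC)c1I | intermediate
4 | (2E)-3-(2-iodo-3,4,5-trimethoxyphenyl)prop-2-en-1-ol | OC/C=C/c1cc(OC)c(OC)c(OC)c1I | intermediate
5 | propargyl alcohol (prop-2-yn-1-ol) | C#CCO | starting material
6 | (2E)-3-[2-(3-hydroxyprop-1-yn-1-yl)-3,4,5-trimethoxyphenyl]prop-2-en-1-ol | OC/C=C/c1cc(OC)c(OC)c(OC)c1C#CCO | intermediate
7 | cyclic vinylalanate, not isolated: disodium salt of 2,2-bis(2-methoxyethoxy)-3-aryl-2,5-dihydro-1,2-oxaluminol-2-uide, aryl = 2-[(1E)-3-oxidoprop-1-en-1-yl]-3,4,5-trimethoxyphenyl; aluminium on C1, cis to CH2O | COCCO[Al-]1(OCCOC)OCC=C1c1c(/C=C/C[O-])cc(OC)c(OC)c1OC.[Na+].[Na+] | intermediate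
8 | (2E)-3-{2-[(1Z)-3-hydroxy-1-iodoprop-1-en-1-yl]-3,4,5-trimethoxyphenyl}prop-2-en-1-ol (iodine cis to CH2OH) | OC/C=C/c1cc(OC)c(OC)c(OC)c1/C(I)=C/CO | intermediate
9 | 3,4-dimethoxyphenylboronic acid | COc1ccc(B(O)O)cc1OC | starting material
10 | (2E)-3-{2-[(1E)-1-(3,4-dimethoxyphenyl)-3-hydroxyprop-1-en-1-yl]-3,4,5-trimethoxyphenyl}prop-2-en-1-ol (dimethoxyphenyl cis to CH2OH, ring A trans to it) | OC/C=C/c1cc(OC)c(OC)c(OC)c1/C(=C/CO)c1ccc(OC)c(OC)c1 | intermediate
11 | trans-cyclohexane-1,2-dicarboxylic acid (one enantiomer; this unit is drawn without its configuration here, in 12 to 15 and in F5 to F7) | OC(=O)C1CCCCC1C(=O)O | starting material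
12 | trans-cyclohexane-1,2-dicarbonyl dichloride | ClC(=O)C1CCCCC1C(=O)Cl | intermediate
13 | 14-membered macrocyclic diester in which the trans-cyclohexane-1,2-dicarbonyl unit bridges the two allylic oxygens of 10; C3=C4 is E, and at C1=C2 the dimethoxyphenyl group is cis to CH2O | COc1ccc(/C2=C\COC(=O)C3CCCCC3C(=O)OC/C=C/c3cc(OC)c(OC)c(OC)c32)cc1OC | intermediate
14 | ortho-quinodimethane, not isolated: trans-2,3-dihydronaphthalene isomer of 13 with C2–C3 formed, exocyclic C1=C8a and C4=C4a, ring A dearomatised, C2 configured as in 15, C3 hydrogen trans to C2 hydrogen, 10-membered trans-diester bridge | COc1ccc(C2=C3C(OC)=C(OC)C(OC)=CC3=C[C@@H]3COC(=O)C4CCCCC4C(=O)OC[C@@H]23)cc1OC | intermediate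
15 | cyclic trans-cyclohexane-1,2-dicarboxylate (10-membered diester ring) of [(1R,2S)-1-(3,4-dimethoxyphenyl)-6,7,8-trimethoxy-1,2-dihydronaphthalene-2,3-diyl]dimethanol | COc1ccc([C@@H]2c3c(cc(OC)c(OC)c3OC)C=C3COC(=O)C4CCCCC4C(=O)OC[C@@H]23)cc1OC | intermediate
16 | [(1R,2S)-1-(3,4-dimethoxyphenyl)-3-(hydroxymethyl)-6,7,8-trimethoxy-1,2-dihydronaphthalen-2-yl]methanol (CNP0274357.1) | COc1ccc([C@@H]2c3c(cc(OC)c(OC)c3OC)C=C(CO)[C@H]2CO)cc1OC | target

Step count and risks

Total: 10 steps. Longest linear sequence: 9 steps (1, 2, 3, 4, 6, 8, 10, 13, 15, 16); step 7 is a one-step side branch. Only step 9 carries the label.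

Step 9 (carries the label). Three things are most likely to go wrong:
- The two helical senses of closure may be poorly discriminated, because the 14-membered ring may leave both twisted rotamers populated or let them interconvert in the excited state. This would cost throughput but not purity, since the tether makes the two outcomes diastereomers.
- The wrong hydrogen may migrate (from C2 to C4), which would move the double bond to C1=C2 and erase C1.
- The excited state may be diverted into E/Z isomerisation or [2+2] closure of the two vinyl groups, and the product may undergo secondary ring opening under the same light.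

Fallback (thermal, known reactions only, setting out from 1 and returning at 16): Stobbe condensation of 1 with diethyl succinate (KOtBu, tBuOH) would give the half-ester (3E)-3-(ethoxycarbonyl)-4-(3,4,5-trimethoxyphenyl)but-3-enoic acid F1, in which ring A is cis to the CH2CO2H arm. Activation as the mixed pivalic anhydride and acylation of lithiated (R)-4-benzyloxazolidin-2-one would give the imide F2. An Evans syn-aldol reaction (Bu2BOTf, iPr2NEt, CH2Cl2, −78 °C) with 3,4-dimethoxybenzaldehyde would set C2 and give the β-hydroxy imide F3. CF3CO2H in CH2Cl2 would ionise the benzylic alcohol, and ring A would close C1–C8a trans to the C2 acyl group (intramolecular Friedel–Crafts alkylation) to give the dihydronaphthalene imide ester F4. LiAlH4 would reduce the imide and the ester and return to the route at 16. Here the auxiliary fixes C2, and C1 follows from C2 in the cationic ring closure.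

Step 8. Most likely to go wrong: chain growth (oligomerisation) instead of ring closure, and epimerisation of the tether through ketene formation from the acid chloride under base. Fallback (stepwise, from 10 and 11, returning at 13): heating 11 with acetyl chloride would give the trans-anhydride hexahydro-2-benzofuran-1,3-dione F5. Slow addition of F5 to 10 (DMAP, CH2Cl2) would open it at either hydroxyl and give two hydroxy acids, the cinnamyl-acylated mono-ester F6 and the diarylallyl-acylated mono-ester F7. The mixture needs no separation: Yamaguchi macrolactonisation (2,4,6-trichlorobenzoyl chloride, Et3N, then DMAP, toluene, high dilution) of either isomer closes the same ring and returns to the route at 13.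

Step 5. Most likely to go wrong: competing hydroalumination of the cinnamyl double bond directed by its own alkoxide, or loss of regiocontrol so that aluminium ends up on C2. Fallback (from 4, returning at 8): silylation (tBuMe2SiCl, imidazole) would give the silyl ether F8. Sonogashira coupling with 5 would give the mono-protected enyne F9. With only the propargylic hydroxyl free to direct the reagent, NaAlH2(OCH2CH2OMe)2 then I2 would give the vinyl iodide F10. Bu4NF would remove the silyl group and return to the route at 8.

Step 4. Most likely to go wrong: slow oxidative addition into the electron-rich, doubly ortho-substituted aryl iodide, so that copper-mediated homocoupling of 5 takes over. Fallback (changed order of bond formation, from 2, returning at 6): coupling of 2 with 5 at the aldehyde stage, where the formyl group activates the iodide, would give the alkynyl aldehyde F11. Horner–Wadsworth–Emmons olefination would give the enoate F12. Reduction with iBu2AlH would return to the route at 6.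

Further compounds

F1 | step 9 | (3E)-3-(ethoxycarbonyl)-4-(3,4,5-trimethoxyphenyl)but-3-enoic acid | CCOC(=O)/C(CC(=O)O)=C/c1cc(OC)c(OC)c(OC)c1
F2 | step 9 | (4R)-4-benzyl-3-[(3E)-3-(ethoxycarbonyl)-4-(3,4,5-trimethoxyphenyl)but-3-enoyl]-1,3-oxazolidin-2-one | CCOC(=O)/C(CC(=O)N1[C@H](Cc2ccccc2)COC1=O)=C/c1cc(OC)c(OC)c(OC)c1
F3 | step 9 | (4R)-4-benzyl-3-[(2R,3E)-2-[(R)-(3,4-dimethoxyphenyl)(hydroxy)methyl]-3-(ethoxycarbonyl)-4-(3,4,5-trimethoxyphenyl)but-3-enoyl]-1,3-oxazolidin-2-one | CCOC(=O)/C(=C/c1cc(OC)c(OC)c(OC)c1)[C@@H](C(=O)N1[C@H](Cc2ccccc2)COC1=O)[C@@H](O)c1ccc(OC)c(OC)c1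
F4 | step 9 | ethyl (1R,2S)-2-{[(4R)-4-benzyl-2-oxo-1,3-oxazolidin-3-yl]carbonyl}-1-(3,4-dimethoxyphenyl)-6,7,8-trimethoxy-1,2-dihydronaphthalene-3-carboxylate (numbering as in 16) | COc1ccc([C@@H]2c3c(cc(OC)c(OC)c3OC)C=C(C(=O)OCC)[C@H]2C(=O)N2[C@H](Cc3ccccc3)COC2=O)cc1OC
F5 | step 8 | trans-hexahydro-2-benzofuran-1,3-dione | O=C1OC(=O)C2CCCCC12
F6 | step 8 | hydroxy acid: mono-ester of 11 at the cinnamyl oxygen of 10 | OC(=O)C1CCCCC1C(=O)OC/C=C/c1cc(OC)c(OC)c(OC)c1/C(=C/CO)c1ccc(OC)c(OC)c1
F7 | step 8 | hydroxy acid: mono-ester of 11 at the diarylallyl oxygen of 10 | OC/C=C/c1cc(OC)c(OC)c(OC)c1/C(=C/COC(=O)C1CCCCC1C(=O)O)c1ccc(OC)c(OC)c1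
F8 | step 5 | tert-butyl{[(2E)-3-(2-iodo-3,4,5-trimethoxyphenyl)prop-2-en-1-yl]oxy}dimethylsilane | CC(C)(C)[Si](C)(C)OC/C=C/c1cc(OC)c(OC)c(OC)c1I
F9 | step 5 | 3-{2-[(1E)-3-{[tert-butyl(dimethyl)silyl]oxy}prop-1-en-1-yl]-3,4,5-trimethoxyphenyl}prop-2-yn-1-ol | CC(C)(C)[Si](C)(C)OC/C=C/c1cc(OC)c(OC)c(OC)c1C#CCO
F10 | step 5 | (2Z)-3-{2-[(1E)-3-{[tert-butyl(dimethyl)silyl]oxy}prop-1-en-1-yl]-3,4,5-trimethoxyphenyl}-3-iodoprop-2-en-1-ol | CC(C)(C)[Si](C)(C)OC/C=C/c1cc(OC)c(OC)c(OC)c1/C(I)=C/CO
F11 | step 4 | 2-(3-hydroxyprop-1-yn-1-yl)-3,4,5-trimethoxybenzaldehyde | COc1cc(C=O)c(C#CCO)c(OC)c1OC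
F12 | step 4 | ethyl (2E)-3-[2-(3-hydroxyprop-1-yn-1-yl)-3,4,5-trimethoxyphenyl]prop-2-enoate | CCOC(=O)/C=C/c1cc(OC)c(OC)c(OC)c1C#CCO
A1 | alternative 1 | furan–enyne: 2-[1-(3,4-dimethoxyphenyl)-2,3-bis(tert-butyldimethylsilyloxymethyl)hex-3-en-5-yn-1-yl]-3,4-dimethoxyfuran, stereocentres as in 16, alkyne cis to C2 | COc1ccc([C@H](c2occ(OC)c2OC)[C@H](CO[Si](C)(C)C(C)(C)C)/C(CO[Si](C)(C)C(C)(C)C)=C\C#C)cc1OC
A2 | alternative 1 | trans-1-(3,4-dimethoxyphenyl)-2,3-bis(tert-butyldimethylsilyloxymethyl)-7,8-dimethoxy-1,2-dihydronaphthalen-6-ol | COc1ccc([C@@H]2c3c(cc(O)c(OC)c3OC)C=C(CO[Si](C)(C)C(C)(C)C)[C@H]2CO[Si](C)(C)C(C)(C)C)cc1OC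
A3 | alternative 2 | 2-(3,4-dimethoxybenzyl)-3,4,5-trimethoxybenzaldehyde | COc1ccc(Cc2c(C=O)cc(OC)c(OC)c2OC)cc1OC
A4 | alternative 2 | dimethyl fumarate | COC(=O)/C=C/C(=O)OC
A5 | alternative 2 | dimethyl 1-(3,4-dimethoxyphenyl)-4-hydroxy-6,7,8-trimethoxy-1,2,3,4-tetrahydronaphthalene-2,3-dicarboxylate (aryl and C2 ester trans, aryl and hydroxyl cis) | COc1ccc([C@@H]2c3c(cc(OC)c(OC)c3OC)[C@H](O)[C@H](C(=O)OC)[C@H]2C(=O)OC)cc1OC
A6 | alternative 3 | dienyl orthoformate: dimethyl (3E)-4-(3,4-dimethoxyphenyl)-2-(3,4,5-trimethoxybenzylidene)but-3-en-1-yl orthoformate, ring A cis to the styryl group | COC(OC)OC/C(=C/c1cc(OC)c(OC)c(OC)c1)/C=C/c1ccc(OC)c(OC)c1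
A7 | alternative 3 | methoxytetrahydrofuran (cyclic acetal, acetal carbon as a mixture) fused across C2–C3 of the trans-1-(3,4-dimethoxyphenyl)-6,7,8-trimethoxy-1,2-dihydronaphthalene | COc1ccc([C@@H]2c3c(cc(OC)c(OC)c3OC)C=C3COC(OC)[C@@H]23)cc1OC
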